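(The data were generated by integration with made-up constants, noise included.)

Minute first what the meeting had to settle: how far flask alpha gets by 9.7 min, and the two orders at the outset.

| flask | J | G | E | time |
|---|---|---|---|---|
| theta | 0.800 M | 0.880 M | 0.0640 M |  |
| gamma | 0.400 M | 0.480 M | 0.0640 M |  |
| delta | 0.800 M | 0.880 M | 0.0960 M |  |
| eta | 2.40 M | 0.880 M | 0.0640 M |  |
| alpha | 0.800 M | 0.880 M | 0.130 M | 9.7 min |

| run | time / min | [X] / M |
|---|---|---|
| theta run | 0.39 | 0.033 |
| theta run | 0.87 | 0.082 |
| theta run | 1.9 | 0.173 |
| theta run | 4.3 | 0.334 |
| theta run | 9.7 | 0.462 |
| gamma run | 0.39 | 0.011 |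
| gamma run | 0.87 | 0.040 |
| gamma run | 1.9 | 0.093 |
| gamma run | 4.3 | 0.183 |
| gamma run | 9.7 | 0.264 |
| delta run | 0.39 | 0.045 |
| delta run | 0.87 | 0.121 |
| delta run | 1.9 | 0.246 |
| delta run | 4.3 | 0.433 |
| delta run | 9.7 | 0.541 |
| eta run | 0.39 | 0.050 |
| eta run | 0.87 | 0.104 |
| eta run | 1.9 | 0.212 |
| eta run | 4.3 | 0.375 |
| eta run | 9.7 | 0.500 |

(scatter of a reading: 0.004 M)

- reaction order in [E] at the outset, round the charge of the theta run, defined at two percent of the J turned into X
- reaction order in [G] at the outset, round the charge of the theta run, defined at two percent of the J turned into X
- X in the alpha run at 9.7 min, as a share of the J charged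

- Overall: J + G -> X, with E as catalyst.
- Constant volume, constant temperature.
- The analysis sees a species whether free or bound.
- An order is taken over about fifteen percent of the charge, up and down.

The first speaker proposed to reckon a large term and then a small correction. For the large term she drew a pseudo-first-order line in cG through the 4.3 min reading of a run, counting one G per X. This gave slopes of 0.111 /min in theta and 0.158 /min in delta. Carried to 9.7 min, the lines reach cX of 0.580 M in theta and 0.689 M in delta, but the readings there are lower than that, at 0.462 M and 0.541 M.

The second speaker asked that the correction be named. She called it the late retention, the cX read at 9.7 min divided by the cX on the line. It is 0.796 in theta and 0.785 in delta, with a geometric mean of 0.791. Delta has 1.50 times the cE of theta at the same cJ and cG, so she proposed to carry this retention to alpha, which has those same cJ and cG.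

The first speaker then reckoned alpha. The two slopes give an order in cE of 0.863, which belongs to the slope up to that reading and is not the outset order asked. Alpha's slope is therefore 0.205 /min, and its line reaches 0.759 M, less than the 0.800 M of J, the limiting reagent. The retention brings this down to 0.600 M, which is 75.0 % of the J charged.

The forecaster put alpha at 73 %, within 68 % to 79 %, with orders of 1 in cE and 0.9 in cG, and said the late slowing “looks like time-based catalyst loss”. The speakers' reckoning stood 2 percentage points above the forecast.

The flask gives 72.3 % in alpha, with outset orders of 0.83 in cE and 0.65 in cG.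

    E + J → EJ (10.80 /M/min)
    EJ + G → Gy (3.144 /M/min)
    Gy → X + E (32.52 /min)
    X → Xi (0.02958 /min)
    2 G → Wy (0.05448 /M/min)

Alpha's late retention is therefore 0.762, lower than the 0.791 read from theta and delta. The main reason alpha stops short of its J charge is the reaction of X to Xi, which accounts for 59 % of what is missing. In the alpha run without that step, X reaches 88.7 % of the J charged, and the late retention against the same line rises to 0.935.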